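**Assumption:** the target is the (1R,5R,6R) isomer (acetoxy and oxirane oxygen cis on the ring); natural (R)-(+)-pulegone is the only source of chirality.

## Retrosynthetic overview

1. The enone C=C and the acetate go on last (desaturation, acetylation), so the ring methyl carbon is a temporary, purchased stereocentre (from pulegone) that is erased at the end.
2. The oxirane comes from hydroxyl-directed nucleophilic epoxidation of a 2-farnesyl-4-hydroxy-5-methylcyclohex-2-enone (the free C4–OH and the C5–Me reinforce each other).
3. The C4–O bond comes from a singlet-oxygen [4+2] cycloaddition onto the silyl dienol ether of the farnesyl enone; the transient 2,3-dioxabicyclo[2.2.2]octene collapses to the γ-hydroxy enone.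
4. The farnesyl group goes on by α-iodination and Stille coupling of (R)-5-methylcyclohex-2-enone, made from pulegone by the thiophenoxide/retro-aldol route.
5. Ring order: carbocycle bought; endoperoxide ring formed and opened in step 8; oxirane formed in step 9.

## Route

**Step 1**
Reactants: 1, (R)-(+)-pulegone
Product: 2, pulegone oxide, (6R)-2,2,6-trimethyl-1-oxaspiro[2.5]octan-4-one (both spiro epimers)
Conditions: 30% H2O2, LiOH, MeOH, 0 °C → rt
Reagents that add atoms: hydrogen peroxide, OO
Why: Weitz–Scheffer nucleophilic epoxidation of the enone; the spiro-centre configuration is irrelevant because it is destroyed in step 2.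

**Step 2**
Reactants: 2, pulegone oxide
Product: 3, (5R)-5-methyl-2-(phenylsulfanyl)cyclohexan-1-one (cis/trans mixture at C2)
Conditions: PhSH, NaH, THF, reflux
Reagents that add atoms: thiophenol, Sc1ccccc1
Why: thiolate opens the epoxide at the α-carbon and the resulting β-alkoxide undergoes retro-aldol loss of acetone, which places sulfur regiospecifically on the carbon remote from the methyl; C5 is untouched.

**Step 3**
Reactants: 3
Product: 4, (5R)-5-methylcyclohex-2-en-1-one
Conditions: NaIO4, MeOH/H2O, 0 °C → rt; then CaCO3, toluene, 90 °C
Reagents that add atoms: none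
Why: sulfide oxidation followed by thermal sulfoxide syn-elimination; the only β-hydrogens are on C3, so the enone forms regiospecifically without touching C5.

**Step 4**
Reactants: 4
Product: 5, (5R)-2-iodo-5-methylcyclohex-2-en-1-one
Conditions: I2, pyridine, CH2Cl2, 0 °C → rt
Reagents that add atoms: iodine, II
Why: Johnson α-iodination of an enone (pyridine conjugate addition, enolate iodination, elimination).

**Step 5**
Reactants: 6, (2E,6E)-farnesyl bromide
Product: 7, tributyl[(2E,6E)-3,7,11-trimethyldodeca-2,6,10-trien-1-yl]stannane
Conditions: Bu3SnLi (from Bu3SnH, LDA), THF, –78 °C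
Reagents that add atoms: tributyltin hydride (as Bu3SnLi), CCCC[SnH](CCCC)CCCC
Why: SN2 displacement of the primary allylic bromide by the stannyl anion at low temperature, keeping the 2E geometry.

**Step 6**
Reactants: 5 and 7
Product: 8, (5R)-5-methyl-2-[(2E,6E)-3,7,11-trimethyldodeca-2,6,10-trien-1-yl]cyclohex-2-en-1-one
Conditions: Pd2(dba)3 (cat.), AsPh3, CuI, NMP, 50 °C
Reagents that add atoms: none beyond 7
Why: Stille coupling of the α-iodoenone; reductive elimination at the unsubstituted allyl terminus gives the linear farnesyl group with the olefin geometry retained.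

**Step 7**
Reactants: 8
Product: 9, trimethyl{[(5S)-5-methyl-2-farnesylcyclohexa-1,3-dien-1-yl]oxy}silane (used crude; the descriptor changes by CIP only, the methyl is spatially unchanged)
Conditions: KOt-Bu, THF/DMPU, –78 → –20 °C; TMSCl, –78 °C; non-aqueous work-up
Reagents that add atoms: chlorotrimethylsilane, C[Si](C)(C)Cl
Why: an equilibrating base gives the through-conjugated (γ-deprotonated) dienolate, and O-silylation gives the linear 1-silyloxy-1,3-diene; the C5–H is not acidic, so the stereocentre survives.

**Step 8**
Reactants: 9
Product: 10, (4R,5S)-4-hydroxy-5-methyl-2-farnesylcyclohex-2-en-1-one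
Conditions: O2, hν, TPP (cat.), CH2Cl2, –78 °C, stopped when the diene is consumed; then PPh3; mild methanolic work-up
Reagents that add atoms: oxygen (as singlet oxygen), O=O
Why: [4+2] cycloaddition of singlet oxygen across C1/C4 of the electron-rich diene gives a 1-silyloxy-2,3-dioxabicyclo[2.2.2]oct-5-ene, which collapses to the γ-(silyl)peroxy enone and is reduced to the alcohol. Oxygen should add anti to the adjacent C5-methyl, setting C4 trans to it; I expect only moderate selectivity (about 4:1, minor epimer removed by chromatography). The diene is far more reactive than the chain olefins, which limits the competing ene reaction.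

**Step 9**
Reactants: 10
Product: 11, (1R,4S,5R,6R)-5-hydroxy-4-methyl-1-farnesyl-7-oxabicyclo[4.1.0]heptan-2-one
Conditions: t-BuOOH, Triton B (cat.), THF, 0 °C
Reagents that add atoms: tert-butyl hydroperoxide, CC(C)(C)OO
Why: nucleophilic epoxidation touches only the enone; the peroxide is delivered syn to the free C4–OH (hydrogen bonding) and anti to the C5-methyl, a matched pair, so both oxirane carbons are set cis to the hydroxyl.

**Step 10**
Reactants: 11
Product: 12, (1R,4S,5R,6R)-5-acetoxy-4-methyl-1-farnesyl-7-oxabicyclo[4.1.0]heptan-2-one
Conditions: Ac2O, pyridine, DMAP (cat.), CH2Cl2, 0 °C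
Reagents that add atoms: acetic anhydride, CC(=O)OC(C)=O
Why: simple acylation of the secondary alcohol with retention.

**Step 11**
Reactants: 12
Product: 13, target, (1R,5R,6R)-4-methyl-2-oxo-1-[(2E,6E)-3,7,11-trimethyldodeca-2,6,10-trien-1-yl]-7-oxabicyclo[4.1.0]hept-3-en-5-yl acetate
Conditions: LiHMDS, THF, –78 °C; PhSeCl; then 30% H2O2, pyridine, CH2Cl2, 0 °C → rt
Reagents that add atoms: none
Why: the ketone can enolise only toward C3 (the other α-carbon is the quaternary oxirane carbon). Selenenylation occurs trans to the methyl, which leaves the C4–H syn for selenoxide syn-elimination. This installs the enone and erases the temporary methyl stereocentre, leaving the three target centres.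

## Compound list

1 | (R)-(+)-pulegone | C[C@@H]1CCC(=C(C)C)C(=O)C1 | starting material
2 | pulegone oxide | C[C@@H]1CCC2(OC2(C)C)C(=O)C1 | intermediate
3 | (5R)-5-methyl-2-(phenylsulfanyl)cyclohexanone | C[C@@H]1CCC(Sc2ccccc2)C(=O)C1 | intermediate
4 | (R)-5-methylcyclohex-2-enone | C[C@@H]1CC=CC(=O)C1 | intermediate
5 | (R)-2-iodo-5-methylcyclohex-2-enone | C[C@@H]1CC=C(I)C(=O)C1 | intermediate
6 | (2E,6E)-farnesyl bromide | BrC/C=C(\C)CC/C=C(\C)CCC=C(C)C | starting material
7 | tributyl[(2E,6E)-farnesyl]stannane | CCCC[Sn](CCCC)(CCCC)C/C=C(\C)CC/C=C(\C)CCC=C(C)C | intermediate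
8 | (R)-2-farnesyl-5-methylcyclohex-2-enone | C[C@@H]1CC=C(C/C=C(\C)CC/C=C(\C)CCC=C(C)C)C(=O)C1 | intermediate
9 | TMS dienol ether of 8 | C[C@@H]1C=CC(C/C=C(\C)CC/C=C(\C)CCC=C(C)C)=C(O[Si](C)(C)C)C1 | intermediate
10 | (4R,5S)-2-farnesyl-4-hydroxy-5-methylcyclohex-2-enone | C[C@@H]1[C@@H](O)C=C(C/C=C(\C)CC/C=C(\C)CCC=C(C)C)C(=O)C1 | intermediate
11 | (1R,4S,5R,6R)-epoxy alcohol | O[C@@H]1[C@@H](C)CC(=O)[C@]2(C/C=C(\C)CC/C=C(\C)CCC=C(C)C)O[C@H]12 | intermediate
12 | (1R,4S,5R,6R)-epoxy acetate | CC(=O)O[C@@H]1[C@@H](C)CC(=O)[C@]2(C/C=C(\C)CC/C=C(\C)CCC=C(C)C)O[C@H]12 | intermediate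
13 | CID121596208 | CC(=O)O[C@@H]1C(C)=CC(=O)[C@]2(C/C=C(\C)CC/C=C(\C)CCC=C(C)C)O[C@H]12 | target

## Step count

Total steps: 11. Longest linear sequence: 10 (1 → 13 through steps 1–4 and 6–11).

## Three steps most likely to fail

1. **Step 8 (singlet-oxygen cycloaddition).** Facial control by a single adjacent methyl may be modest, and the farnesyl olefins can undergo ene oxidation. Fallback: make 10 without photo-oxygenation from (–)-quinic acid. The butane-diacetal-protected 4,5-dihydroxycyclohex-2-enone is α′-alkylated with farnesyl bromide, then treated with Me2CuLi, with conjugate addition anti to C4–O followed by β-elimination of the C5 alkoxide. There C4–O is purchased and the methyl is the relayed centre.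
2. **Step 6 (Stille coupling).** α- versus γ-allyl transfer and E/Z erosion are possible. Fallback: drop the tin chemistry and C-alkylate sulfide 3 at C2 with farnesyl bromide (NaH), then oxidise and eliminate the sulfoxide. Alternatively, 1,4-reduce 4 with L-Selectride, trap the enolate with 6, and re-desaturate.
3. **Step 11 (selenenylation/elimination with an acetate and α-epoxy ketone present).** Acyl transfer or attack on the chain olefins by selenium oxidants could interfere. Fallback: carry C4–OH as a TES ether (TESOTf/Et3N gives the ether and the silyl enol ether together), introduce the enone by Saegusa–Ito oxidation (Pd(OAc)2), then desilylate and acetylate last.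

Step 7 is also a regiochemical risk (linear versus cross-conjugated dienol ether); if it fails, the quinic-acid fallback under point 1 bypasses it as well.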